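A neighbour of flask epsilon, charged with 1.5 M of partner A, is where we want to end, so we look for a rule that shows the excess of partner A over substrate openly.

| flask | substrate | partner A | gas | temperature | time | remark |
|---|---|---|---|---|---|---|
| zeta | 0.74 M | 0.888 M | 200 mM (held) | −25 °C | 50 min |  |
| beta | 0.74 M | 0.888 M | 200 mM (held) | 5 °C | 50 min |  |
| eta | 0.74 M | 0.888 M | 200 mM (held) | 35 °C | 50 min |  |
| epsilon | 0.74 M | 0.888 M | 200 mM (held) |  | 50 min | at −25 °C until 10 min, from then on at 35 °C |

* the flask that comes out highest in amount of open intermediate, in percent of the substrate charged, or "all alike" when all lie within 1.5 percentage points (zeta / beta / eta / epsilon / all alike)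
* open intermediate at the end, in percent of the substrate charged, zeta
* open intermediate at the end, in percent of the substrate charged, beta
* open intermediate at the end, in percent of the substrate charged, eta
* open intermediate at the end, in percent of the substrate charged, epsilon

- at the start none of partner B is dissolved
- constants are those at 35 °C; use the activation energies and enthalpies for any other temperature

    partner B + partner A → second intermediate (k1 = 0.0160 L mol⁻¹ s⁻¹, Ea1 = 62.0 kJ mol⁻¹)
    open intermediate + second intermediate → target (k2 = 6.68 × 10⁻⁴ L mol⁻¹ s⁻¹, Ea2 = 61.0 kJ mol⁻¹)
    gas ⇌ partner B, rate k3*(csat - [partner B]) (k3 = 0.226 s⁻¹, csat = 200 mM)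
    target ⇌ isomer of the product (K4 = 0.734, k4 = 6.22 × 10⁻⁴ s⁻¹, Ea4 = 97.0 kJ mol⁻¹, ΔH4 = −50.0 kJ mol⁻¹)
    substrate + partner B → open intermediate (k5 = 0.0534 L mol⁻¹ s⁻¹, Ea5 = 65.0 kJ mol⁻¹)
    (constants at 35 °C)

Partner B enters from the held gas with coefficient 0.226 s⁻¹, while in flask eta at the start the charges remove it at 0.0537 s⁻¹; since supply is faster than that, we take [partner B] as 200 mM for our estimate. So substrate decays in a pseudo-first-order way, and the share turned is one minus the exponential of minus (rate constant × 200 mM × time). In zeta this gives 6.71%. In beta, at 5 °C, it gives 87.5%, but that is conversion, a ceiling for open intermediate.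

With [partner B] taken so, at 35 °C substrate has a half-life of 1.08 min, and partner A lasts 5.21 min on average. But open intermediate and second intermediate destroy each other, one of each, so that step leaves their difference unchanged, and once substrate and partner A have both turned over, the difference equals the excess, 0.148 M. Dividing the two rates, we find that in our estimate the ratio [second intermediate]/[open intermediate] starts at 1.20 and grows exponentially at the excess clock, the rate constant of their reaction at 35 °C times the excess, 0.00593 min⁻¹. We start it 5.21 min late, and [open intermediate] is then the excess divided by (ratio minus one). That gives 35.4% for eta. For epsilon, hot for 40.0 min, it gives 42.1%.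

The forecast gives 6.7% for zeta, 84.6% for beta, 36% for eta and 42.9% for epsilon: “so beta comes out highest”. Its beta lies below our ceiling, and its eta and epsilon lie a little above our figures.

The simulation gives beta as highest, with 6.70% in zeta, 84.7% in beta, 36.1% in eta and 43.0% in epsilon.

In epsilon, 98.6% of the substrate still stood at 10.0 min, half was turned by 11.2 min, and open intermediate stood at 74.9% at 25.0 min, with 6.24% of the charged partner A left, before falling to 43.0% at 50.0 min, where the ratio reads 1.46 against the clock's 1.48. In the neighbour of epsilon the excess is 0.760 M, so the clock runs at 0.0305 min⁻¹, faster than in epsilon, and it gives 21.2%; that flask ends at 22.1%.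

The numbers are assumed.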